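**Plan**

1. Numbering (labdane-type): ring A = C1–C5 + C10 (4,4-dimethyl), ring B = C5–C10 (6-OAc, 7-oxo, 8-CH3 = C17, 10-CH3 = C20), ring C = cyclobutane C8–C9–C14–C15, ring D = cyclopentane C9/C11–C14 (13-CH3 = C16, 13-OH).
2. Retrosynthetic cuts, in this order: the C5–H and C6–H bonds (back to a 6-acetoxy-5-en-7-one, itself from the 7-ketone by autoxidation); C3–C4 (ring A); C9–C14 with C8–C15 (rings D and C); C9–C11 with a 1,3-shift of the ring B carbonyl; C10–C1 and C10–CH3.
3. Forward: ring B is (R)-carvone. Its α′-carbon is quaternised to C10 (CH3, then a (Z)-3-bromoallyl arm = C1–C3). A C11–C16 chain cut from (S)-linalool is added at C9 and the oxygen moved to C7. Rings D and C form together by intramolecular enone–alkene [2+2] photocycloaddition. Ring A is closed last by a 6-exo reductive Heck cyclisation.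
4. Feature that makes the key event possible: the quaternary C4 of ring A hangs on C5 of ring B exactly where carvone carries C(CH3)=CH2. Carbopalladation of that alkene at its inner carbon by C3 leaves palladium on a CH2 whose neighbour C4 has no hydrogen, so hydride capture turns it into the second C4 methyl.
5. Helpers and their removal: the C2=C3 double bond (from the alkenyl bromide) and the C5 stereocentre of carvone (erased in the diosphenol, then re-set) are dealt with in the last hydrogenation; the O13 triethylsilyl group is cleaved in step 14.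
6. Stereochemistry: C5 of carvone sets C10 (alkylation anti to isopropenyl); C5 and the C10 methyl set C8, C9 and C14 (α-face cycloaddition); C13 is the carbinol carbon of (S)-linalool; 5α-H and 6β-OAc arise together by α-face syn-hydrogenation.

Key step: step 12

Assumption: (S)-(+)-linalool and ethyl (Z)-3-bromoacrylate are taken as purchasable in high enantiomeric and geometric purity; the enantiomeric purity of the linalool fixes the diastereomeric purity at C13.

**Route**

Step 1
Reactants: 1 ethyl (2Z)-3-bromoprop-2-enoate
Product: 2 (2Z)-3-bromoprop-2-en-1-ol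
Conditions: i-Bu2AlH (2.2 equiv), CH2Cl2, −78 °C; aq. KNaC4H4O6 (potassium sodium tartrate)
Reagents that add atoms: none
Why: Low-temperature hydride reduction of a conjugated ester to the allylic alcohol should proceed 1,2 without touching the alkenyl C–Br bond or the Z geometry, and no stereocentre is formed.

Step 2
Reactants: 2 (2Z)-3-bromoprop-2-en-1-ol
Product: 3 (1Z)-1,3-dibromoprop-1-ene
Conditions: PBr3 (0.4 equiv), Et2O, 0 °C
Reagents that add atoms: phosphorus tribromide, BrP(Br)Br
Why: Conversion of a primary allylic alcohol into the bromide with PBr3 (SN2 displacement of the phosphite ester by bromide) should leave the Z-alkenyl bromide untouched; no stereocentre is formed.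

Step 3
Reactants: 4 (S)-(+)-linalool [(3S)-3,7-dimethylocta-1,6-dien-3-ol]
Product: 5 triethyl{[(3S)-3,7-dimethylocta-1,6-dien-3-yl]oxy}silane
Conditions: Et3SiOTf, 2,6-lutidine, CH2Cl2, −78 to 0 °C
Reagents that add atoms: triethylsilyl trifluoromethanesulfonate, CC[Si](CC)(CC)OS(=O)(=O)C(F)(F)F
Why: Silylation of the hindered tertiary allylic alcohol with a silyl triflate and a hindered base should be fast and leaves the future C13 stereocentre untouched; the ether later tolerates the organometallic step.

Step 4
Reactants: 5 triethyl{[(3S)-3,7-dimethylocta-1,6-dien-3-yl]oxy}silane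
Product: 7 (4S)-4-methyl-4-[(triethylsilyl)oxy]hex-5-enal, via ozonide 6 (not isolated)
Conditions: O3 (1.0 equiv), CH2Cl2, −78 °C; then PPh3, −78 °C to rt
Reagents that add atoms: ozone, [O-][O+]=O
Why: Chemoselective ozonolysis: the electron-rich trisubstituted alkene reacts with ozone far faster than the monosubstituted vinyl group next to the quaternary centre, so one equivalent should cleave only the former, and reductive work-up of the ozonide gives the aldehyde.

Step 5
Reactants: 7 (4S)-4-methyl-4-[(triethylsilyl)oxy]hex-5-enal
Product: 8 (4S)-4-methyl-4-[(triethylsilyl)oxy]hex-5-enoic acid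
Conditions: NaClO2, NaH2PO4, 2-methylbut-2-ene, t-BuOH/H2O, 0 °C to rt
Reagents that add atoms: sodium chlorite, [Na+].[O-]Cl=O
Why: Pinnick oxidation (buffered chlorite with 2-methylbut-2-ene as hypochlorite scavenger) should take the aldehyde to the acid without affecting the vinyl group, the silyl ether or the stereocentre.

Step 6
Reactants: 8 (4S)-4-methyl-4-[(triethylsilyl)oxy]hex-5-enoic acid
Product: 10 triethyl{[(3S)-5-iodo-3-methylpent-1-en-3-yl]oxy}silane, via thiohydroxamate ester 9 (not isolated)
Conditions: 1-hydroxypyridine-2(1H)-thione, N,N'-dicyclohexylcarbodiimide, DMAP (catalytic), CH2Cl2, 0 °C, dark; then CHI3, visible light, rt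
Reagents that add atoms: iodoform, IC(I)I
Why: Barton decarboxylative iodination: the thiohydroxamate ester fragments in a radical chain to CO2 and the primary C11 radical, which abstracts iodine from iodoform, and a pent-4-enyl radical of this kind has no fast cyclisation path, so the chain shortened by one carbon should be obtained with C13 intact.

Step 7
Reactants: 11 (R)-(−)-carvone
Product: 13 (5R)-2,6-dimethyl-5-(prop-1-en-2-yl)cyclohex-2-en-1-one (both C6 epimers), via lithium enolate 12 (not isolated)
Conditions: LiN(i-Pr)2, THF, −78 °C; then MeI, −78 to 0 °C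
Reagents that add atoms: iodomethane, CI
Why: Kinetic α′-deprotonation of carvone (C6, the future C10) and C-methylation of the lithium enolate is a standard enolate alkylation; the new centre forms as a mixture that is of no consequence because it is planarised again in step 8.

Step 8
Reactants: 13 (5R)-2,6-dimethyl-5-(prop-1-en-2-yl)cyclohex-2-en-1-one; 3 (1Z)-1,3-dibromoprop-1-ene
Product: 15 (5S,6S)-6-[(2Z)-3-bromoprop-2-en-1-yl]-2,6-dimethyl-5-(prop-1-en-2-yl)cyclohex-2-en-1-one (bromoallyl trans and methyl cis to isopropenyl), via lithium enolate 14 (not isolated)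
Conditions: LiN(i-Pr)2, THF, −78 to 0 °C; then DMPU, 3, −78 °C to rt
Reagents that add atoms: none
Why: Alkylation of the tetrasubstituted α′-enolate with the allylic bromide end of 3 (SN2; the alkenyl bromide is inert) should occur on the face anti to the adjacent isopropenyl group, which makes the quaternary C10 with the bromoallyl arm trans and the methyl cis to isopropenyl.

Step 9
Reactants: 10 triethyl{[(3S)-5-iodo-3-methylpent-1-en-3-yl]oxy}silane; 15 (5S,6S)-6-[(2Z)-3-bromoprop-2-en-1-yl]-2,6-dimethyl-5-(prop-1-en-2-yl)cyclohex-2-en-1-one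
Product: 18 tertiary allylic alcohol from 1,2-addition of the side chain to the carbonyl of 15 (both carbinol epimers), via alkyllithium 16 (not isolated), via organocerium dichloride 17 (not isolated)
Conditions: 10, t-BuLi (2.1 equiv), Et2O/pentane, −78 °C; CeCl3, THF, −78 °C; then 15, −78 to −40 °C; aq. NH4Cl
Reagents that add atoms: none
Why: Iodine–lithium exchange, transmetalation to the weakly basic organocerium reagent and its 1,2-addition to the hindered enone carbonyl (future C9) should give the tertiary allylic alcohol without halogen–metal exchange at the alkenyl bromide or conjugate addition; the carbinol centre forms as a mixture that is removed in step 10.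

Step 10
Reactants: 18 tertiary allylic alcohol
Product: 19 (4S,5S)-4-[(2Z)-3-bromoprop-2-en-1-yl]-2,4-dimethyl-3-{(3S)-3-methyl-3-[(triethylsilyl)oxy]pent-4-en-1-yl}-5-(prop-1-en-2-yl)cyclohex-2-en-1-one
Conditions: pyridinium chlorochromate (C5H5NH)[CrO3Cl], NaOAc, 4 Å molecular sieves, CH2Cl2, rt
Reagents that add atoms: pyridinium chlorochromate, [O-][Cr](=O)(=O)Cl.c1cc[nH+]cc1
Why: Dauben–Babler oxidative transposition: the chromate ester of the tertiary allylic alcohol undergoes a [3,3] shift from C9 to C7 and is oxidised there, which should give the transposed tetrasubstituted enone and delete the carbinol stereocentre while C5, C10 and C13 stay untouched.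

Step 11
Reactants: 19 the enone
Product: 20 tricyclic 7-ketone (rings B, C, D): 8β-CH3; cyclobutane C8–C15–C14–C9 on the α face; cyclopentane C9/C11–C14 with (13S)-CH3 and OSiEt3; 10β-CH3; 10α-[(2Z)-3-bromoprop-2-enyl]; 5β-(prop-1-en-2-yl)
Conditions: hν (366 nm), degassed MeCN, 0 °C
Reagents that add atoms: none
Why: Intramolecular enone–alkene [2+2] photocycloaddition through the enone triplet: by the rule of five C9 should bond first to C14 through the three-atom tether and C15 then closes onto C8 to give the straight, cis-fused cyclobutane, both bonds forming on the α face of ring B anti to the β-oriented C10 methyl and C5 isopropenyl groups, which sets C9, C8 and C14, while the alkenyl bromide is not excited at this wavelength and C13 is carried in from 10.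

Step 12
Reactants: 20 tricyclic 7-ketone
Product: 21 tetracyclic 7-ketone with ring A closed: 4,4-dimethyl; C2=C3 double bond; 5α-H (trans A/B); 13-OSiEt3
Conditions: Pd(OAc)2 (10 mol %), PPh3 (30 mol %), HCO2Na (2 equiv), Et4NCl, DMF, 80 °C
Reagents that add atoms: none
Why: Zerovalent palladium (formed in situ from Pd(OAc)2 and PPh3) should insert into the (Z)-alkenyl C3–Br bond, the alkenylpalladium bromide then adds syn across the isopropenyl C=C in a 6-exo-trig carbopalladation that forms C3–C4 and leaves palladium on the former CH2, and because C4 is now quaternary this alkylpalladium has no β-hydrogen, exchanges bromide for formate, loses CO2 and reductively eliminates C–H to give the second C4 methyl and zerovalent palladium. The closest known reaction type is the intramolecular reductive Heck (hydride-capture) cyclisation that builds all-carbon quaternary centres from 1,1-disubstituted alkenes. Ring A is closed in the 6-exo mode and ends trans-fused because its two arms, C1 on C10 and C4 on C5, are already trans on ring B, and the Z geometry of C2=C3 is what lets C3 reach C4. No new stereocentre is formed (C4 carries two methyls) and C5, C8, C9, C10, C13 and C14 are not touched. The step needs 6-exo over 7-endo insertion, which the tether length secures, and it needs hydride capture to outrun both direct reduction of the alkenylpalladium and 3-exo attack of the alkylpalladium on the new C2=C3 bond, which fast intramolecular insertion and an excess of formate should secure; the weakly basic medium keeps the C7 ketone from competing by α-alkenylation.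

Step 13
Reactants: 21 tetracyclic 7-ketone
Product: 23 6-hydroxy-5-en-7-one (diosphenol; 13-OSiEt3; C2=C3 retained), via 6,7-dione 22 (not isolated)
Conditions: KOt-Bu, O2 (1 atm), t-BuOH/THF, rt; aq. NH4Cl
Reagents that add atoms: dioxygen, O=O
Why: Base-mediated autoxidation of a ketone to a diosphenol: C6 is the only enolisable position next to the C7 carbonyl (C8 is quaternary), its potassium enolate should take up O2 to give the 6,7-dione, and this enolises toward C5 to the conjugated 6-hydroxy-5-en-7-one, which deliberately erases the C5 stereocentre so that C5 and C6 can be set together in step 16.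

Step 14
Reactants: 23 diosphenol silyl ether
Product: 24 6,13-dihydroxy-5-en-7-one (free tertiary alcohol)
Conditions: HF·pyridine, pyridine, THF, 0 °C to rt
Reagents that add atoms: none
Why: Fluoride cleavage of the tertiary triethylsilyl ether under buffered, weakly acidic conditions should free O13 without ionising the tertiary carbinol next to the cyclobutane and without affecting the diosphenol.

Step 15
Reactants: 24 6,13-dihydroxy-5-en-7-one
Product: 25 6-acetoxy-13-hydroxy-5-en-7-one (diosphenol acetate)
Conditions: Ac2O, pyridine, 0 °C to rt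
Reagents that add atoms: acetic anhydride, CC(=O)OC(C)=O
Why: O-Acetylation of the acidic diosphenol hydroxyl with acetic anhydride in pyridine should give the enol acetate selectively, because the tertiary C13 hydroxyl is not acylated in the absence of an acyl-transfer catalyst.

Step 16
Reactants: 25 diosphenol acetate
Product: 26 CNP0330581.1 (6β-acetoxy-13-hydroxy-7-oxo tetracycle; 5α-H; 13S)
Conditions: H2 (50 bar), Pd/C, EtOAc, rt
Reagents that add atoms: none
Why: Heterogeneous syn-hydrogenation saturates the C2=C3 helper alkene and should add both hydrogens to the tetrasubstituted C5=C6 enol acetate from the α face, because the β face is screened by the C10 methyl, the 4β methyl and the C8 methyl, which sets 5α-H (trans A/B) and 6α-H, that is the axial 6β-acetate, in one event under neutral conditions that do not epimerise C6.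

**Compound list**

1 | ethyl (2Z)-3-bromoprop-2-enoate | CCOC(=O)/C=C\Br | starting material
2 | (2Z)-3-bromoprop-2-en-1-ol | OC/C=C\Br | intermediate
3 | (1Z)-1,3-dibromoprop-1-ene | BrC/C=C\Br | intermediate
4 | (S)-(+)-linalool | C=C[C@@](C)(O)CCC=C(C)C | starting material
5 | triethyl{[(3S)-3,7-dimethylocta-1,6-dien-3-yl]oxy}silane | C=C[C@@](C)(O[Si](CC)(CC)CC)CCC=C(C)C | intermediate
6 | ozonide (1,2,4-trioxolane) of 5 at the trisubstituted alkene | C=C[C@@](C)(O[Si](CC)(CC)CC)CCC1OOC(C)(C)O1 | intermediate (not isolated)
7 | (4S)-4-methyl-4-[(triethylsilyl)oxy]hex-5-enal | C=C[C@@](C)(O[Si](CC)(CC)CC)CCC=O | intermediate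
8 | (4S)-4-methyl-4-[(triethylsilyl)oxy]hex-5-enoic acid | C=C[C@@](C)(O[Si](CC)(CC)CC)CCC(O)=O | intermediate
9 | 2-thioxopyridin-1(2H)-yl ester of 8 (thiohydroxamate ester) | C=C[C@@](C)(O[Si](CC)(CC)CC)CCC(=O)On1ccccc1=S | intermediate (not isolated)
10 | triethyl{[(3S)-5-iodo-3-methylpent-1-en-3-yl]oxy}silane | C=C[C@@](C)(O[Si](CC)(CC)CC)CCI | intermediate
11 | (R)-(−)-carvone | CC1=CC[C@H](CC1=O)C(C)=C | starting material
12 | lithium α′-enolate of carvone | CC1=CC[C@H](C=C1O[Li])C(C)=C | intermediate (not isolated)
13 | (5R)-2,6-dimethyl-5-(prop-1-en-2-yl)cyclohex-2-en-1-one (C6 epimers) | CC1=CC[C@H](C(C)C1=O)C(C)=C | intermediate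
14 | lithium α′-enolate of 13 | CC1=CC[C@H](C(C)=C1O[Li])C(C)=C | intermediate (not isolated)
15 | (5S,6S)-6-[(2Z)-3-bromoprop-2-en-1-yl]-2,6-dimethyl-5-(prop-1-en-2-yl)cyclohex-2-en-1-one | CC1=CC[C@H]([C@](C)(C/C=C\Br)C1=O)C(C)=C | intermediate
16 | [(3S)-3-methyl-3-(triethylsilyloxy)pent-4-en-1-yl]lithium | C=C[C@@](C)(O[Si](CC)(CC)CC)CC[Li] | intermediate (not isolated)
17 | [(3S)-3-methyl-3-(triethylsilyloxy)pent-4-en-1-yl]cerium dichloride | C=C[C@@](C)(O[Si](CC)(CC)CC)CC[Ce](Cl)Cl | intermediate (not isolated)
18 | tertiary allylic alcohol from 17 and 15 (carbinol epimers) | CC1=CC[C@H]([C@](C)(C/C=C\Br)C1(O)CC[C@](C)(O[Si](CC)(CC)CC)C=C)C(C)=C | intermediate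
19 | (4S,5S)-4-[(2Z)-3-bromoprop-2-en-1-yl]-2,4-dimethyl-3-{(3S)-3-methyl-3-[(triethylsilyl)oxy]pent-4-en-1-yl}-5-(prop-1-en-2-yl)cyclohex-2-en-1-one | CC1=C(CC[C@](C)(O[Si](CC)(CC)CC)C=C)[C@@](C)(C/C=C\Br)[C@@H](CC1=O)C(C)=C | intermediate
20 | tricyclic 7-ketone (rings B, C, D; 10α-(Z)-bromoallyl; 5β-isopropenyl; 13-OSiEt3) | O=C1[C@@]2(C)C[C@H]3[C@@]2(CC[C@]3(C)O[Si](CC)(CC)CC)[C@@](C)(C/C=C\Br)[C@@H](C1)C(C)=C | intermediate
21 | tetracyclic 7-ketone (ring A closed; C2=C3; 5α-H; 13-OSiEt3) | O=C1[C@@]2(C)C[C@H]3[C@@]2(CC[C@]3(C)O[Si](CC)(CC)CC)[C@@]2(C)CC=CC(C)(C)[C@@H]2C1 | intermediate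
22 | tetracyclic 6,7-dione (13-OSiEt3) | O=C1[C@@]2(C)C[C@H]3[C@@]2(CC[C@]3(C)O[Si](CC)(CC)CC)[C@@]2(C)CC=CC(C)(C)[C@@H]2C1=O | intermediate (not isolated)
23 | 6-hydroxy-5-en-7-one (diosphenol; 13-OSiEt3) | O=C1[C@@]2(C)C[C@H]3[C@@]2(CC[C@]3(C)O[Si](CC)(CC)CC)[C@@]2(C)CC=CC(C)(C)C2=C1O | intermediate
24 | 6,13-dihydroxy-5-en-7-one | O=C1[C@@]2(C)C[C@H]3[C@@]2(CC[C@]3(C)O)[C@@]2(C)CC=CC(C)(C)C2=C1O | intermediate
25 | 6-acetoxy-13-hydroxy-5-en-7-one (C2=C3 retained) | O=C1[C@@]2(C)C[C@H]3[C@@]2(CC[C@]3(C)O)[C@@]2(C)CC=CC(C)(C)C2=C1OC(C)=O | intermediate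
26 | CNP0330581.1 | CC(=O)O[C@@H]1C(=O)[C@@]2(C)C[C@H]3[C@@]2(CC[C@]3(C)O)[C@@]2(C)CCCC(C)(C)[C@H]12 | target

**Count and risks**

Total step count: 16. Longest linear sequence: 12 steps (4 to 26 through steps 3–6 and 9–16).

Step 16 (final hydrogenation). Hydrogen uptake may stall at the tetrasubstituted enol acetate, which is flanked by two quaternary carbons. Part of the hydrogen may also be delivered from the β face, or the axial acetate may epimerise on handling. The fallback keeps the C5 configuration that carvone already provides and brings in O6 by a different logic. It sets out from 21. Hydrogenation (H2, Pd/C, EtOAc) of the ring A alkene alone should give the saturated trans-fused 7-ketone F1. LiN(SiMe3)2 then Ac2O gives the C6=C7 enol acetate F2. Dimethyldioxirane should epoxidise it from the open α face to the 6α,7α-epoxy 7β-acetate F3. Heating in toluene triggers the enol ester epoxide rearrangement, a 1,2-acyloxy shift with inversion at C6, to the 6β-acetoxy 7-ketone silyl ether F4. HF·pyridine then returns the route at 26.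

Step 11 (photocycloaddition). The enone triplet may be diverted to the bromoalkene arm on C10 or the isopropenyl group on C5 (crossed cycloaddition). Reversible biradical formation may also scramble the Z geometry of the bromoalkene, and facial selectivity may be incomplete. The fallback carries the C1–C3 arm through the irradiation as a silylalkyne, which is a poor partner for the triplet and has no geometry to lose. It sets out from 13. Enolate formation with LiN(i-Pr)2 and alkylation with 3-bromo-1-(trimethylsilyl)prop-1-yne gives the propargylated ketone F5. Addition of 17 gives the carbinol F6, and (C5H5NH)[CrO3Cl] gives the transposed enone F7. Irradiation at 366 nm gives the tricyclic silylalkyne F8. AgNO3 (catalytic) with N-bromosuccinimide in acetone gives the 1-bromoalkyne F9. Syn-hydroboration with dicyclohexylborane followed by protonolysis with AcOH should give the (Z)-alkenyl bromide, returning the route at 20.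

Step 12 (reductive Heck cyclisation). The alkenylpalladium may be reduced by formate before it inserts, the alkylpalladium may be trapped by 3-exo attack on the new alkene, or insertion may be slow next to the congested core. The fallback replaces carbopalladation by a radical/nickel cross-electrophile logic and sets out from 20. Markovnikov hydrobromination of the isopropenyl group by hydrogen-atom transfer (Co(acac)2 catalytic, TsBr, Et3SiH, t-BuOOH) gives the tertiary bromide F10. Intramolecular reductive coupling of the tertiary alkyl bromide with the (Z)-alkenyl bromide (NiI2, 4,4′-di-tert-butyl-2,2′-bipyridine, Zn, MgCl2, pyridine, DMA) should form C3–C4 with retention of the alkene geometry, returning the route at 21.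

**Further compounds**

F1 | step 16 | saturated tetracyclic 7-ketone (5α-H; 13-OSiEt3) | O=C1[C@@]2(C)C[C@H]3[C@@]2(CC[C@]3(C)O[Si](CC)(CC)CC)[C@@]2(C)CCCC(C)(C)[C@@H]2C1
F2 | step 16 | C6=C7 enol acetate of F1 | CC(=O)OC=1[C@@]2(C)C[C@H]3[C@@]2(CC[C@]3(C)O[Si](CC)(CC)CC)[C@@]2(C)CCCC(C)(C)[C@@H]2C=1
F3 | step 16 | 6α,7α-epoxy 7β-acetate from F2 | CC(=O)O[C@]12[C@@]3(C)C[C@H]4[C@@]3(CC[C@]4(C)O[Si](CC)(CC)CC)[C@@]3(C)CCCC(C)(C)[C@@H]3[C@H]1O2
F4 | step 16 | 13-O-triethylsilyl ether of 26 | CC(=O)O[C@@H]1C(=O)[C@@]2(C)C[C@H]3[C@@]2(CC[C@]3(C)O[Si](CC)(CC)CC)[C@@]2(C)CCCC(C)(C)[C@H]12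
F5 | step 11 | (5S,6S)-2,6-dimethyl-5-(prop-1-en-2-yl)-6-[3-(trimethylsilyl)prop-2-yn-1-yl]cyclohex-2-en-1-one | CC1=CC[C@H]([C@](C)(CC#C[Si](C)(C)C)C1=O)C(C)=C
F6 | step 11 | tertiary allylic alcohol from 17 and F5 (carbinol epimers) | CC1=CC[C@H]([C@](C)(CC#C[Si](C)(C)C)C1(O)CC[C@](C)(O[Si](CC)(CC)CC)C=C)C(C)=C
F7 | step 11 | transposed enone with silylpropargyl arm | CC1=C(CC[C@](C)(O[Si](CC)(CC)CC)C=C)[C@@](C)(CC#C[Si](C)(C)C)[C@@H](CC1=O)C(C)=C
F8 | step 11 | tricyclic 7-ketone with silylpropargyl arm | O=C1[C@@]2(C)C[C@H]3[C@@]2(CC[C@]3(C)O[Si](CC)(CC)CC)[C@@](C)(CC#C[Si](C)(C)C)[C@@H](C1)C(C)=C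
F9 | step 11 | tricyclic 7-ketone with 3-bromoprop-2-ynyl arm | O=C1[C@@]2(C)C[C@H]3[C@@]2(CC[C@]3(C)O[Si](CC)(CC)CC)[C@@](C)(CC#CBr)[C@@H](C1)C(C)=C
F10 | step 12 | tricyclic 7-ketone with 5β-(2-bromopropan-2-yl) group | O=C1[C@@]2(C)C[C@H]3[C@@]2(CC[C@]3(C)O[Si](CC)(CC)CC)[C@@](C)(C/C=C\Br)[C@@H](C1)C(C)(C)Br
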